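## Structural features

The target is a monocyclic γ-butyrolactone with ring atoms O1, C2 (carbonyl), C3, C4 and C5; this lactone numbering is used throughout, while the systematic names number the same ring as a tetrahydrofuran (lactone C5 = position 2, C4 = position 3, C3 = position 4). C3 carries an exocyclic methylene conjugated with the lactone carbonyl, C4 a free carboxylic acid, and C5 an unbranched fifteen-carbon chain of thirteen methylenes ending in a methyl ketone (14-oxopentadecyl). The only stereocentres, C4 (S) and C5 (R), are adjacent, and the carboxyl and the chain are trans on the ring. The α-methylene lactone is the fragile part: it is a Michael acceptor, and the C4 hydrogen, allylic and α to the carboxyl, allows epimerisation or migration of the double bond into the ring under base or heat. The distant methyl ketone is enolisable and would compete in any enolate, carboxylation or hydride chemistry aimed at the ring. The real difficulty is therefore the absolute and relative configuration of the C4/C5 pair on an otherwise featureless chain, together with telling two ketone-level carbons apart (C5 before reduction and the chain ketone). The key step uses the fact that O1–C5 is a carbinol C–O bond and C4 is α to a carboxyl: with the ring opened and C5 at the ketone level, C4 is the acidic carbon of a β-keto ester, so it racemises freely and one face-selective hydride transfer to C5 can fix both centres.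

## Logic of the disconnections

17 ⇒ 16. No skeletal bond is cut; the chain ketone is traced back to a cyclic ketal. The reason lies in the next disconnection, whose reagent would also carboxylate a free methyl ketone. The gain is that the two enolisable sites are distinguished. The demand is a final hydrolysis mild enough for the methylene lactone.

16 ⇒ 13. The exocyclic C3=CH2 bond is cut, so that the most fragile group is introduced last onto a saturated lactone acid. The forward step must activate C3 in the presence of the free C4 acid without touching the C4 hydrogen. This is met by carboxylation at C3 (14), aminomethylation (15) and decarboxylative elimination.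

13 ⇒ 11. The C4 carboxyl is traced to its methyl ester (O–CH3 bond), which keeps the acid masked during protection and equilibration. The forward hydrolysis also opens the lactone (12), so the plan relies on the fact that only the five-membered lactone can re-form on acidification.

11 ⇒ 9. The acyl–oxygen bond C2–O1 and the two ketal C–O bonds are cut, giving an acyclic hydroxy diester with a free chain ketone (through 10). The ring is reduced to a chain with two adjacent stereocentres, and the lactone ester stage is the one place where C4 can be equilibrated to trans. The forward demand is closure onto the CH2 ester only, and equilibration without eliminative ring opening.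

9 ⇒ 8. The C5–H bond is cut; this is the key disconnection. Two stereocentres collapse into a prochiral ketone and one racemic, configurationally labile centre. The forward step must deliver hydride to one face of the chelated ketone, racemise the neighbouring centre faster than it reduces, and leave the remote ketone alone.

8 ⇒ 6 + 7. The C4–C5 bond between the acyl carbon and the succinate carbon is cut. Polarity inversion of the aldehyde of 6 lets it add to the alkene of 7, which supplies C2, C3, C4 and the C4 carboxyl in one piece. The aldehyde must react as an acyl anion equivalent in preference to self-condensation, and the chain ketone must stay out.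

6 ⇒ 4. The aldehyde carbon and the ketone carbon are reconnected as a ring C=C bond. A sixteen-carbon chain with two different carbonyl ends is thereby derived from a fifteen-membered carbocycle, and the aldehyde/methyl ketone distinction is encoded in the substitution of the alkene. The forward cleavage (through 5) must not over-oxidise the aldehyde.

4 ⇒ 3 ⇒ 1 + 2. The alkene is traced by formal hydration to the tertiary alcohol 3, and 3 to 1 and 2 by cutting the ring C–CH3 bond. Both are commercial. The only demand is that elimination gives the ring alkene.

## Other disconnections considered

Alternative 1: The cut is the ring bond C3–C4, made together with the exocyclic alkene. The substrate would be the epoxy propargyl ether A2, in which the ether carbon (future C5) is already R and a terminal epoxide sits on the neighbouring carbon. In the forward step Cp2TiCl (trivalent titanium, from Cp2TiCl2 and Zn) would open the epoxide homolytically to the secondary radical at the future C4. This radical closes 5-exo-dig onto the alkyne, and reduction and protonation of the vinyl radical would give the tetrahydrofuran alcohol A1 with the methylene in place.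
- In its favour: ring, C3–C4 bond and the sensitive alkene arise in one operation, so no late carboxylation chemistry at C3 is needed; on this point it is better than the chosen plan. The epoxide configuration is irrelevant because that carbon becomes a radical.
- Against it here: A1 is at the wrong oxidation level at two carbons. The primary alcohol must become the C4 acid, and the ring CH2 next to oxygen must be oxidised to the lactone carbonyl. That allylic oxidation normally calls for hexavalent chromium (CrO3·2pyridine type reagents) in the presence of the ketal and the new alkene.
- Further drawbacks: A2 needs its own enantioselective synthesis, titanium is used in more than stoichiometric amount, and a wrong C4 epimer cannot be repaired because C4 is not acidic at the alcohol level.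
- Comparison: on structure, both plans reach the trans C4/C5 pair, but the chosen one arrives with every carbon at its final oxidation state. On mechanism, a substrate-controlled radical closure stands against a catalyst-controlled hydride transfer that creates both centres from a racemate. On step economy the alternative is expected to be two to three steps longer.

Alternative 2: The cut is the exocyclic C4–CO2H bond. The substrate would be the (R)-butenolide A4 with the ketal-protected chain at C5. In the forward step HCO2K, a thiol hydrogen-atom-transfer catalyst and photoexcited 4CzIPN would generate the CO2 radical anion. It adds as a nucleophilic radical to the β-carbon C4 from the face opposite the C5 chain, and the α-carbonyl radical at C3 is then reduced and protonated to give the acid A3.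
- In its favour: A3 is the same compound as 13, so the free acid would be obtained without a methyl ester, without base hydrolysis and without reopening the lactone; on this point it is better than the chosen plan. Regiochemistry is secured by polarity, and the trans relation by the existing C5 centre, a control at least equal to the diastereoselectivity of the hydrogenation.
- Against it here: the C5–H of A4 is allylic, α to oxygen and vinylogously α to the carbonyl. Both the thiyl radical and the basic formate could remove it and racemise the only stereocentre the step relies on.
- Further drawbacks: the CO2 radical anion is a strong one-electron reductant and may reduce A4 (saturation or reductive C5–O cleavage) instead of adding. A4 must also be made enantiopure from a chain whose ketone is already protected, which 6 does not offer selectively.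
- Comparison: on structure, the plans converge on the same acid. On mechanism, the alternative relays chirality from a pre-made, labile centre, whereas the chosen plan creates C5 and C4 together under catalyst control and can repair C4. On step economy the alternative saves two steps after its key step but is expected to spend at least as many on A4, so the totals are about equal.

Alternative 3: The cut is the ring bond O1–C5, made by oxidation of a C–H bond. The substrate would be the half ester A6, an (R)-2-alkylsuccinate with the free acid on the CH2 arm and the methyl ester on the stereocentre. In the forward step the acid would bind a chiral Mn(OTf)2(pdp)-type catalyst and H2O2 would generate a high-valent manganese oxo carboxylate. A 1,7-hydrogen transfer from the γ-methylene (future C5) gives a carbon radical, and rebound of the bound carboxylate oxygen closes the lactone to A5.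
- In its favour: A5 is the same compound as 10, and the free ketone should be tolerated. A6 could be reached from 6 in two steps (Stobbe condensation, then asymmetric alkene hydrogenation), so the step count to the common intermediate is equal to that of the chosen plan. Ring closure by C–H functionalisation is more redox-economic than reduction followed by lactonisation; on this point it is the better.
- Against it here: the γ-methylene is an unactivated secondary position, inductively deactivated by the ester on the adjacent carbon. The other, more electron-rich methylenes of the long chain are open to undirected oxidation by the same oxidant.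
- Further drawbacks: the catalyst must choose one of two diastereotopic hydrogens in a pairing with the C4 centre that may be matched or mismatched, and C4 needs a second asymmetric step of its own.
- Comparison: on structure, both plans pass through the same lactone ester. On mechanism, the chosen plan differentiates a chelating ketone from a non-chelating one, a difference of functional group, whereas the alternative must differentiate nearly identical C–H bonds. On step economy the two are equal.

Key step: step 5

Remark on the chemistry: 4 is used as its E/Z mixture, because both ring-alkene geometries are cleaved to the same keto aldehyde.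

## Route

Step 1
Reactants: 1 cyclopentadecanone; 2 methylmagnesium bromide
Product: 3 1-methylcyclopentadecan-1-ol
Conditions: MeMgBr (1.5 equiv), THF, 0 °C to rt; then 1 M HCl, 0 °C
Reagents that add atoms: methylmagnesium bromide (compound 2), C[Mg]Br
Why: Grignard 1,2-addition of the methyl nucleophile to the unhindered ring ketone gives the tertiary alcohol; no stereocentre is formed, and ketone returned by enolisation can be recycled.

Step 2
Reactants: 3 1-methylcyclopentadecan-1-ol
Product: 4 1-methylcyclopentadec-1-ene (E/Z mixture)
Conditions: TsOH·H2O (5 mol%), toluene, reflux, Dean–Stark
Reagents that add atoms: none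
Why: Acid-catalysed E1 dehydration of the tertiary alcohol under equilibrating conditions should favour the trisubstituted ring alkene (Zaitsev product); a minor exocyclic isomer would only return 1 in step 3 and is separable there.

Step 3
Reactants: 4 1-methylcyclopentadec-1-ene
Product: 6 15-oxohexadecanal, via ozonide 5 (not isolated)
Conditions: O3, CH2Cl2, −78 °C; then PPh3 (1.1 equiv), −78 °C to rt
Reagents that add atoms: ozone, [O-][O+]=O
Why: Criegee ozonolysis: 1,3-dipolar cycloaddition, cycloreversion and recombination give ozonide 5, which PPh3 reduces to the keto aldehyde without over-oxidation; the substituted alkene carbon becomes the methyl ketone and the CH carbon the aldehyde.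

Step 4
Reactants: 6 15-oxohexadecanal; 7 dimethyl maleate
Product: 8 dimethyl 2-(15-oxohexadecanoyl)succinate (racemic)
Conditions: 7 (1.5 equiv), 3-benzyl-5-(2-hydroxyethyl)-4-methylthiazolium chloride (15 mol%), Et3N (0.5 equiv), 1,4-dioxane, 80 °C, N2
Reagents that add atoms: dimethyl maleate (compound 7), COC(=O)/C=C\C(=O)OC
Why: Stetter reaction: the thiazol-2-ylidene adds to the aldehyde, the Breslow intermediate (acyl anion equivalent) adds 1,4 to the doubly activated alkene and the carbene is released. The methyl ketone cannot form a Breslow intermediate, excess 7 suppresses acyloin self-condensation, and the new centre is formed racemic, which is what step 5 requires.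

Step 5
Reactants: 8 dimethyl 2-(15-oxohexadecanoyl)succinate (racemic)
Product: 9 dimethyl (2S)-2-[(1R)-1-hydroxy-15-oxohexadecyl]succinate
Conditions: RuCl2[(R)-BINAP](dmf)n (1 mol%), H2 (80 atm), CH2Cl2, 50 °C
Reagents that add atoms: none
Why: Under H2 the precatalyst gives a divalent ruthenium monohydride; the acyl ketone oxygen and the ester carbonyl on succinate C2 chelate it, hydride migrates from ruthenium to the ketone carbon inside the six-membered chelate, and hydrogenolysis of the Ru–O bond releases the β-hydroxy ester. The closest known reaction type is the Noyori hydrogenation of 2-substituted β-keto esters with dynamic kinetic resolution. No ring closes and no skeletal bond forms; only the C–H bond at the future C5 is made. The carbinol centre is set by the ligand: (R)-BINAP delivers hydride to the face that gives (R)-3-hydroxy esters from alkyl β-keto esters, here the (1R) carbinol. The succinate C2 centre (future C4) is set by relative rates: the enantiomers of 8 interconvert through the enol faster than either is reduced, and the catalyst is expected to reduce the (2S) enantiomer faster, so the racemate funnels to the (2S,1R) product. Chemoselectivity comes from the substrate: the remote methyl ketone has no donor group for chelation and simple ketones are not reduced by this diamine-free halide catalyst, while methyl esters in CH2Cl2 exclude ester exchange, ketal formation and early lactonisation. Diastereoselectivity for an acyclic 2-alkyl group is expected to be the weaker control, and the route needs only the C5 face selectivity, because C4 is equilibrated to trans in step 6.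

Step 6
Reactants: 9 dimethyl (2S)-2-[(1R)-1-hydroxy-15-oxohexadecyl]succinate
Product: 11 methyl (2R,3S)-2-[13-(2-methyl-1,3-dioxolan-2-yl)tridecyl]-5-oxotetrahydrofuran-3-carboxylate, via keto lactone ester 10 (not isolated)
Conditions: HOCH2CH2OH (1.5 equiv), TsOH·H2O (5 mol%), toluene, reflux, Dean–Stark; aq. NaHCO3 wash; then DBU (0.3 equiv), toluene, 60 °C
Reagents that add atoms: ethylene glycol, OCCO
Why: Acid-catalysed transesterification closes the γ-lactone from the hydroxyl onto the CH2CO2Me ester (5-exo-trig; a β-lactone with the other ester is not formed), and the same acid converts the methyl ketone into its dioxolane with azeotropic removal of methanol and water. DBU then equilibrates C4 through the ester enolate, so that cis lactone arising from the C2 epimer of 9 is drained to the more stable trans isomer; C5 is a non-acidic carbinol carbon and is not affected, and ring opening from the enolate is stereoelectronically disfavoured in the five-membered ring.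

Step 7
Reactants: 11 methyl (2R,3S)-2-[13-(2-methyl-1,3-dioxolan-2-yl)tridecyl]-5-oxotetrahydrofuran-3-carboxylate
Product: 13 (2R,3S)-2-[13-(2-methyl-1,3-dioxolan-2-yl)tridecyl]-5-oxotetrahydrofuran-3-carboxylic acid, via hydroxy diacid 12 (not isolated)
Conditions: LiOH·H2O (3 equiv), THF–H2O (3:1), 0 °C to rt; then 1 M HCl to pH 3, 0 °C; toluene, 50 °C
Reagents that add atoms: lithium hydroxide, [Li+].[OH-]
Why: Saponification cleaves the methyl ester and also opens the lactone to the dilithium salt of 12; on acidification the γ-hydroxy acid recloses to the five-membered lactone with the CH2CO2H arm, leaving the C4 carboxyl free. Low temperature limits epimerisation and retro-aldol cleavage in the ring-opened ester, and the brief cold acidification to pH 3 should spare the dioxolane.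

Step 8
Reactants: 13 (2R,3S)-2-[13-(2-methyl-1,3-dioxolan-2-yl)tridecyl]-5-oxotetrahydrofuran-3-carboxylic acid
Product: 16 (2R,3S)-4-methylene-2-[13-(2-methyl-1,3-dioxolan-2-yl)tridecyl]-5-oxotetrahydrofuran-3-carboxylic acid, via malonic diacid 14 (not isolated), via Mannich adduct 15 (not isolated)
Conditions: MeOMgOCO2Me (2 M in DMF, 30 equiv), 130 °C, N2; cold 1 M HCl work-up; then 37% aq. CH2O, PhNHMe, NaOAc, AcOH, rt
Reagents that add atoms: formaldehyde, C=O; MeOMgOCO2Me, COC(=O)O[Mg]OC (its CO2 unit is carried only in 14 and 15 and is lost again)
Why: MeOMgOCO2Me carboxylates C3, the only enolisable ring position, as a magnesium chelate; the malonic half acid 14 then undergoes a Mannich reaction with the iminium ion from CH2O and PhNHMe, and adduct 15 fragments by decarboxylative elimination of the amine to the exocyclic alkene. The ketal keeps the chain ketone out of the carboxylation and the Mannich stage, and C4, α only to a carboxylate, is not enolised.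

Step 9
Reactants: 16 (2R,3S)-4-methylene-2-[13-(2-methyl-1,3-dioxolan-2-yl)tridecyl]-5-oxotetrahydrofuran-3-carboxylic acid
Product: 17 (2R,3S)-4-methylene-5-oxo-2-(14-oxopentadecyl)tetrahydrofuran-3-carboxylic acid
Conditions: 1 M HCl, THF, rt
Reagents that add atoms: water, O
Why: Acid-catalysed hydrolysis of the dioxolane through the oxocarbenium ion frees the methyl ketone; dilute acid at room temperature should leave the methylene lactone, the carboxylic acid and both stereocentres untouched.

## Compound list

1 | cyclopentadecanone | O=C1CCCCCCCCCCCCCC1 | starting material
2 | methylmagnesium bromide | C[Mg]Br | starting material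
3 | 1-methylcyclopentadecan-1-ol | CC1(O)CCCCCCCCCCCCCC1 | intermediate
4 | 1-methylcyclopentadec-1-ene (E/Z mixture) | CC1=CCCCCCCCCCCCCC1 | intermediate
5 | 1-methyl-16,17,18-trioxabicyclo[13.2.1]octadecane (ozonide of 4, racemic) | CC12CCCCCCCCCCCCCC(OO1)O2 | intermediate (not isolated)
6 | 15-oxohexadecanal | CC(=O)CCCCCCCCCCCCCC=O | intermediate
7 | dimethyl maleate | COC(=O)/C=C\C(=O)OC | starting material
8 | dimethyl 2-(15-oxohexadecanoyl)succinate (racemic) | COC(=O)CC(C(=O)OC)C(=O)CCCCCCCCCCCCCC(C)=O | intermediate
9 | dimethyl (2S)-2-[(1R)-1-hydroxy-15-oxohexadecyl]succinate | O[C@H](CCCCCCCCCCCCCC(C)=O)[C@H](CC(=O)OC)C(=O)OC | intermediate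
10 | methyl (2R,3S)-5-oxo-2-(14-oxopentadecyl)tetrahydrofuran-3-carboxylate | C1C(=O)O[C@H](CCCCCCCCCCCCCC(C)=O)[C@H]1C(=O)OC | intermediate (not isolated)
11 | methyl (2R,3S)-2-[13-(2-methyl-1,3-dioxolan-2-yl)tridecyl]-5-oxotetrahydrofuran-3-carboxylate | C1C(=O)O[C@H](CCCCCCCCCCCCCC2(C)OCCO2)[C@H]1C(=O)OC | intermediate
12 | (2S)-2-[(1R)-1-hydroxy-14-(2-methyl-1,3-dioxolan-2-yl)tetradecyl]butanedioic acid (formed as its dilithium salt) | O[C@H](CCCCCCCCCCCCCC1(C)OCCO1)[C@H](CC(=O)O)C(=O)O | intermediate (not isolated)
13 | (2R,3S)-2-[13-(2-methyl-1,3-dioxolan-2-yl)tridecyl]-5-oxotetrahydrofuran-3-carboxylic acid | C1C(=O)O[C@H](CCCCCCCCCCCCCC2(C)OCCO2)[C@H]1C(=O)O | intermediate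
14 | (2R,3S)-2-[13-(2-methyl-1,3-dioxolan-2-yl)tridecyl]-5-oxotetrahydrofuran-3,4-dicarboxylic acid (position 4 not defined) | OC(=O)C1C(=O)O[C@H](CCCCCCCCCCCCCC2(C)OCCO2)[C@H]1C(=O)O | intermediate (not isolated)
15 | (2R,3S)-4-[(N-methylanilino)methyl]-2-[13-(2-methyl-1,3-dioxolan-2-yl)tridecyl]-5-oxotetrahydrofuran-3,4-dicarboxylic acid (position 4 not defined) | OC(=O)C1(CN(C)c3ccccc3)C(=O)O[C@H](CCCCCCCCCCCCCC2(C)OCCO2)[C@H]1C(=O)O | intermediate (not isolated)
16 | (2R,3S)-4-methylene-2-[13-(2-methyl-1,3-dioxolan-2-yl)tridecyl]-5-oxotetrahydrofuran-3-carboxylic acid | C=C1C(=O)O[C@H](CCCCCCCCCCCCCC2(C)OCCO2)[C@H]1C(=O)O | intermediate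
17 | (2R,3S)-4-methylene-5-oxo-2-(14-oxopentadecyl)tetrahydrofuran-3-carboxylic acid | C=C1C(=O)O[C@H](CCCCCCCCCCCCCC(C)=O)[C@H]1C(=O)O | target

## Step count and least certain steps

Total step count: 9 steps. Longest linear sequence: 9 steps (1 to 17); the route is fully linear, and 2 and 7 are each consumed in a single step.

**Step 5 (key step).** The most likely failure is incomplete stereoconvergence. If enolisation of 8 in CH2Cl2 is not faster than reduction, the two enantiomers are reduced side by side and the diastereoselectivity drops. Competition of the second succinate ester for the metal could also erode the face selectivity at the carbinol, which nothing downstream can repair. Sulfur residues from step 4 would slow turnover, and long reaction times invite slow reduction of the remote ketone. The C4 outcome is repaired in step 6, provided that equilibration is stopped before eliminative opening of the lactone sets in.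

Fallback, from 6 and back at 10: both centres are set by an auxiliary-controlled aldol that also forms the C4–C5 bond.
- The dibutylboron enolate of methyl 4-[(4S)-4-benzyl-2-oxo-1,3-oxazolidin-3-yl]-4-oxobutanoate F1 is prepared with Bu2BOTf and iPr2NEt in CH2Cl2 at −78 °C; F1 comes from (S)-4-benzyloxazolidin-2-one and methyl 4-chloro-4-oxobutanoate.
- It adds to the aldehyde of 6 in an Evans syn-aldol to give methyl (3S,4R)-3-[(4S)-4-benzyl-2-oxo-1,3-oxazolidine-3-carbonyl]-4-hydroxy-18-oxononadecanoate F2.
- Catalytic TsOH closes the hydroxyl onto the methyl ester to give the trans lactone imide (4S)-4-benzyl-3-[(2R,3S)-5-oxo-2-(14-oxopentadecyl)tetrahydrofuran-3-carbonyl]-1,3-oxazolidin-2-one F3.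
- Methanolysis of the imide with MeOMgBr in MeOH at 0 °C gives 10, which is ketalised as in step 6 without the need for equilibration.

**Step 4.** The enolisable aliphatic aldehyde may self-condense, by acyloin formation through the same Breslow intermediate or by base-mediated aldol reaction. The carbene may also be consumed by conjugate addition to 7, so that conversion stalls.

Fallback, from 6 and back at 8: the bond formed is changed from acyl–Cα to Cα–CH2.
- Roskamp homologation of the aldehyde of 6 with methyl diazoacetate and SnCl2 (10 mol%) in CH2Cl2 gives methyl 3,17-dioxooctadecanoate F4; the ketone does not react.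
- C-alkylation of the β-keto ester with methyl bromoacetate (K2CO3, acetone, rt) gives 8.

**Step 8.** Carboxylation at 130 °C may be incomplete, or 14 may decarboxylate before the Mannich stage and return 13. Loss of the ketal in the acidic work-up would expose the ketone to the Mannich medium, and an excursion to basic or hot conditions could move the new double bond into the ring.

Fallback, from 13 and back at 16: the methylene is built through the lactone enolate.
- The dianion of 13 (NaN(SiMe3)2, 2.2 equiv, THF, −78 °C) is aminomethylated with CH2=NMe2+ I− to give (2R,3S)-4-[(dimethylamino)methyl]-2-[13-(2-methyl-1,3-dioxolan-2-yl)tridecyl]-5-oxotetrahydrofuran-3-carboxylic acid F6.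
- Quaternisation with MeI in MeOH gives [(4S,5R)-4-carboxy-5-[13-(2-methyl-1,3-dioxolan-2-yl)tridecyl]-2-oxotetrahydrofuran-3-yl]-N,N,N-trimethylmethanaminium iodide F7.
- Aqueous NaHCO3 brings about elimination to 16.

**Step 7.** In the ring-opened hydroxy ester, hydroxide may epimerise C4 or trigger retro-aldol cleavage before the ester is hydrolysed. The acidification needed to reclose the lactone may cost the ketal or leave the ring partly open.

Fallback, from 10 and back at 13: hydrolysis is done under acid before protection. Compound 10 is isolated by running step 6 without the diol.
- Heating 10 in 6 M HCl–1,4-dioxane at reflux hydrolyses the ester with the lactone closed and gives (2R,3S)-5-oxo-2-(14-oxopentadecyl)tetrahydrofuran-3-carboxylic acid F5.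
- The ketone of F5 is protected by silyl-transfer ketalisation (TMSOCH2CH2OTMS, cat. TMSOTf, CH2Cl2, −20 °C); aqueous work-up cleaves the transient silyl ester and gives 13.

## Further compounds

F1 | step 5 | methyl 4-[(4S)-4-benzyl-2-oxo-1,3-oxazolidin-3-yl]-4-oxobutanoate | COC(=O)CCC(=O)N1[C@@H](Cc2ccccc2)COC1=O
F2 | step 5 | methyl (3S,4R)-3-[(4S)-4-benzyl-2-oxo-1,3-oxazolidine-3-carbonyl]-4-hydroxy-18-oxononadecanoate | O[C@H](CCCCCCCCCCCCCC(C)=O)[C@H](CC(=O)OC)C(=O)N1[C@@H](Cc2ccccc2)COC1=O
F3 | step 5 | (4S)-4-benzyl-3-[(2R,3S)-5-oxo-2-(14-oxopentadecyl)tetrahydrofuran-3-carbonyl]-1,3-oxazolidin-2-one | C1C(=O)O[C@H](CCCCCCCCCCCCCC(C)=O)[C@H]1C(=O)N2[C@@H](Cc3ccccc3)COC2=O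
F4 | step 4 | methyl 3,17-dioxooctadecanoate | COC(=O)CC(=O)CCCCCCCCCCCCCC(C)=O
F5 | step 7 | (2R,3S)-5-oxo-2-(14-oxopentadecyl)tetrahydrofuran-3-carboxylic acid | C1C(=O)O[C@H](CCCCCCCCCCCCCC(C)=O)[C@H]1C(=O)O
F6 | step 8 | (2R,3S)-4-[(dimethylamino)methyl]-2-[13-(2-methyl-1,3-dioxolan-2-yl)tridecyl]-5-oxotetrahydrofuran-3-carboxylic acid (position 4 not defined) | CN(C)CC1C(=O)O[C@H](CCCCCCCCCCCCCC2(C)OCCO2)[C@H]1C(=O)O
F7 | step 8 | [(4S,5R)-4-carboxy-5-[13-(2-methyl-1,3-dioxolan-2-yl)tridecyl]-2-oxotetrahydrofuran-3-yl]-N,N,N-trimethylmethanaminium iodide (position 3 not defined) | C[N+](C)(C)CC1C(=O)O[C@H](CCCCCCCCCCCCCC2(C)OCCO2)[C@H]1C(=O)O.[I-]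
A1 | alternative 1 | [(2R,3R)-4-methylene-2-[13-(2-methyl-1,3-dioxolan-2-yl)tridecyl]tetrahydrofuran-3-yl]methanol | C=C1CO[C@H](CCCCCCCCCCCCCC2(C)OCCO2)[C@H]1CO
A2 | alternative 1 | 2-[(1R)-14-(2-methyl-1,3-dioxolan-2-yl)-1-(prop-2-yn-1-yloxy)tetradecyl]oxirane (either configuration at the oxirane carbon) | C#CCO[C@H](CCCCCCCCCCCCCC1(C)OCCO1)C2CO2
A3 | alternative 2 | (2R,3S)-2-[13-(2-methyl-1,3-dioxolan-2-yl)tridecyl]-5-oxotetrahydrofuran-3-carboxylic acid | C1C(=O)O[C@H](CCCCCCCCCCCCCC2(C)OCCO2)[C@H]1C(=O)O
A4 | alternative 2 | (5R)-5-[13-(2-methyl-1,3-dioxolan-2-yl)tridecyl]furan-2(5H)-one | O=C1O[C@H](CCCCCCCCCCCCCC2(C)OCCO2)C=C1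
A5 | alternative 3 | methyl (2R,3S)-5-oxo-2-(14-oxopentadecyl)tetrahydrofuran-3-carboxylate | C1C(=O)O[C@H](CCCCCCCCCCCCCC(C)=O)[C@H]1C(=O)OC
A6 | alternative 3 | (3R)-3-(methoxycarbonyl)-18-oxononadecanoic acid | CC(=O)CCCCCCCCCCCCCC[C@H](CC(=O)O)C(=O)OC
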